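**Retrosynthetic overview**
1. Target 24 ⇐ protected enone 23 (acid unmasking) ⇐ silyl enol ether 20 (selenoxide elimination makes C2=C3).
2. (E)-Enol ester of 20 ⇐ terminal alkyne 16 by a proposed hydrozirconation/copper-catalysed acyloxylation with diacyl peroxide 18 (new C–O bond, E geometry).
3. C5 quaternary centre and side chain ⇐ C4=C5 alkene of cycloheptadiene 10 by HAT-initiated Giese coupling, then Weinreb ketone synthesis and CBS reduction.
4. The seven-membered ring, the only carbocycle, is formed once: asymmetric formal [4+3] (cyclopropanation/Cope) of siloxyvinyl diazoacetate 5 with dienyne 8, which sets C6 and C7 cis.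
5. 5 ⇐ methyl levulinate 1; 8 ⇐ 3-(trimethylsilyl)propynal 6.

Assumption: Rh2(PTAD)4 is taken to mean the enantiomer that gives the (6S,7R) sense drawn for 10; ring atoms keep the target's locants in all names (C1 carbonyl carbon, C2 the CH2OH-bearing carbon, C5 quaternary, C6 enol-ester carbon, C7 acetonyl carbon), and the C5 descriptor is R up to 20 and S from 21 on only because the ranking of its neighbours changes.

Step 1
Reactants: 1 methyl levulinate (methyl 4-oxopentanoate)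
Product: 2 methyl 3-(2-methyl-1,3-dioxolan-2-yl)propanoate
Conditions: ethylene glycol, TsOH·H2O (cat.), toluene, reflux, Dean–Stark
Reagents that add atoms: ethylene glycol (OCCO)
Why: Acid-catalysed ketalisation with azeotropic removal of water masks the ketone that becomes the acetonyl carbonyl; no stereocentre.

Step 2
Reactants: 2 methyl 3-(2-methyl-1,3-dioxolan-2-yl)propanoate
Product: 3 methyl 5-(2-methyl-1,3-dioxolan-2-yl)-3-oxopentanoate
Conditions: LiN(i-Pr)2 (2.2 equiv), MeOAc (2.2 equiv), THF, −78 °C; then 2, −78 → 0 °C; AcOH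
Reagents that add atoms: methyl acetate (CC(=O)OC)
Why: Crossed Claisen condensation, in which the lithium enolate of methyl acetate acylates on the ester of 2 and the β-keto ester is held as its enolate until the quench; no stereocentre.

Step 3
Reactants: 3 methyl 5-(2-methyl-1,3-dioxolan-2-yl)-3-oxopentanoate
Product: 4 methyl 2-diazo-5-(2-methyl-1,3-dioxolan-2-yl)-3-oxopentanoate
Conditions: 4-acetamidobenzenesulfonyl azide, Et3N, MeCN, 0 °C → rt
Reagents that add atoms: 4-acetamidobenzenesulfonyl azide (CC(=O)Nc1ccc(cc1)S(=O)(=O)N=[N+]=[N-])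
Why: Regitz diazo transfer to the activated methylene of a β-keto ester; no stereocentre.

Step 4
Reactants: 4 methyl 2-diazo-5-(2-methyl-1,3-dioxolan-2-yl)-3-oxopentanoate
Product: 5 methyl (Z)-3-[(tert-butyldimethylsilyl)oxy]-2-diazo-5-(2-methyl-1,3-dioxolan-2-yl)pent-3-enoate
Conditions: TBSOTf, Et3N, CH2Cl2, 0 °C
Reagents that add atoms: tert-butyldimethylsilyl trifluoromethanesulfonate (CC(C)(C)[Si](C)(C)OS(=O)(=O)C(F)(F)F)
Why: Soft enolisation and O-silylation of the diazo ketone toward its only enolisable side gives the (Z)-siloxyvinyl diazoacetate, the usual vinylcarbenoid precursor; no stereocentre.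

Step 5
Reactants: 6 3-(trimethylsilyl)prop-2-ynal
Product: 7 (E)-2-methyl-5-(trimethylsilyl)pent-2-en-4-ynal
Conditions: 2-(triphenylphosphoranylidene)propanal, CH2Cl2, rt → 40 °C
Reagents that add atoms: 2-(triphenylphosphoranylidene)propanal (CC(C=O)=P(c1ccccc1)(c1ccccc1)c1ccccc1)
Why: Wittig olefination with a formyl-stabilised ylide is (E)-selective and stops after one homologation because the α-branched enal is less electrophilic than the ynal.

Step 6
Reactants: 7 (E)-2-methyl-5-(trimethylsilyl)pent-2-en-4-ynal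
Product: 8 (E)-trimethyl(4-methylhexa-3,5-dien-1-yn-1-yl)silane
Conditions: Ph3PCH3Br, n-BuLi, THF, 0 °C; then 7, 0 °C → rt
Reagents that add atoms: methyltriphenylphosphonium bromide (C[P+](c1ccccc1)(c1ccccc1)c1ccccc1.[Br-])
Why: Wittig methylenation of the enal leaves the existing (E) trisubstituted alkene untouched and gives the 3-methyl-1,3-diene whose terminal alkynyl group is trans to the vinyl group.

Step 7
Reactants: 5 methyl (Z)-3-[(tert-butyldimethylsilyl)oxy]-2-diazo-5-(2-methyl-1,3-dioxolan-2-yl)pent-3-enoate; 8 (E)-trimethyl(4-methylhexa-3,5-dien-1-yn-1-yl)silane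
Product: 10 methyl (6S,7R)-1-[(tert-butyldimethylsilyl)oxy]-5-methyl-7-[(2-methyl-1,3-dioxolan-2-yl)methyl]-6-[(trimethylsilyl)ethynyl]cyclohepta-1,4-diene-2-carboxylate, via cis-divinylcyclopropane 9 (not isolated)
Conditions: Rh2(PTAD)4 (1 mol %, the enantiomer that gives the 6S,7R cycloheptadiene), hexanes, −26 °C (slow addition of 5); then 60 °C
Reagents that add atoms: none
Why: Tandem cyclopropanation/Cope rearrangement (formal [4+3] cycloaddition): the chiral dirhodium carboxylate fixes the face of cyclopropanation of the terminal vinyl group, the cis-divinylcyclopropane rearranges through the boat transition state, and because both reacting termini carry their substituent trans to the cyclopropane (Z enol ether, E enyne) the C6 alkynyl and C7 side chain emerge cis with the absolute sense set by the catalyst.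

Step 8
Reactants: 10 methyl (6S,7R)-1-[(tert-butyldimethylsilyl)oxy]-5-methyl-7-[(2-methyl-1,3-dioxolan-2-yl)methyl]-6-[(trimethylsilyl)ethynyl]cyclohepta-1,4-diene-2-carboxylate
Product: 11 methyl (5R,6S,7R)-1-[(tert-butyldimethylsilyl)oxy]-5-{3-[methoxy(methyl)amino]-3-oxopropyl}-5-methyl-7-[(2-methyl-1,3-dioxolan-2-yl)methyl]-6-[(trimethylsilyl)ethynyl]cyclohept-1-ene-2-carboxylate
Conditions: N-methoxy-N-methylacrylamide, Fe(acac)3 (50 mol %), PhSiH3, EtOH/(CH2OH)2, 60 °C
Reagents that add atoms: N-methoxy-N-methylacrylamide (C=CC(=O)N(C)OC)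
Why: Metal-hydride hydrogen-atom-transfer reductive olefin coupling (Giese-type radical conjugate addition): H adds to C4 of the only electron-rich trisubstituted alkene, and the tertiary C5 radical adds to the acrylamide on the face opposite the cis C6 and C7 substituents, so the new chain is trans to them and the C5 methyl cis, as in the target.

Step 9
Reactants: 11 methyl (5R,6S,7R)-1-[(tert-butyldimethylsilyl)oxy]-5-{3-[methoxy(methyl)amino]-3-oxopropyl}-5-methyl-7-[(2-methyl-1,3-dioxolan-2-yl)methyl]-6-[(trimethylsilyl)ethynyl]cyclohept-1-ene-2-carboxylate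
Product: 12 methyl (5R,6S,7R)-1-[(tert-butyldimethylsilyl)oxy]-5-methyl-5-(4-methyl-3-oxopent-4-en-1-yl)-7-[(2-methyl-1,3-dioxolan-2-yl)methyl]-6-[(trimethylsilyl)ethynyl]cyclohept-1-ene-2-carboxylate
Conditions: isopropenylmagnesium bromide, THF, −20 → 0 °C; then H2O
Reagents that add atoms: isopropenylmagnesium bromide (C=C(C)[Mg]Br)
Why: Weinreb ketone synthesis: the magnesium chelate prevents over-addition and the β-silyloxy enoate (a vinylogous carbonate) is far less electrophilic than the amide; no stereocentre.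

Step 10
Reactants: 12 methyl (5R,6S,7R)-1-[(tert-butyldimethylsilyl)oxy]-5-methyl-5-(4-methyl-3-oxopent-4-en-1-yl)-7-[(2-methyl-1,3-dioxolan-2-yl)methyl]-6-[(trimethylsilyl)ethynyl]cyclohept-1-ene-2-carboxylate
Product: 13 methyl (5R,6S,7R)-1-[(tert-butyldimethylsilyl)oxy]-5-[(3R)-3-hydroxy-4-methylpent-4-en-1-yl]-5-methyl-7-[(2-methyl-1,3-dioxolan-2-yl)methyl]-6-[(trimethylsilyl)ethynyl]cyclohept-1-ene-2-carboxylate
Conditions: (S)-2-methyl-CBS-oxazaborolidine (20 mol %), catecholborane, toluene, −78 °C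
Reagents that add atoms: none
Why: Corey–Bakshi–Shibata reduction: the isopropenyl group acts as the large substituent, so the (S)-oxazaborolidine delivers hydride to give the (3R)-allylic alcohol, and no other ketone competes because C1 is still a silyl enol ether and the acetonyl ketone a ketal.

Step 11
Reactants: 13 methyl (5R,6S,7R)-1-[(tert-butyldimethylsilyl)oxy]-5-[(3R)-3-hydroxy-4-methylpent-4-en-1-yl]-5-methyl-7-[(2-methyl-1,3-dioxolan-2-yl)methyl]-6-[(trimethylsilyl)ethynyl]cyclohept-1-ene-2-carboxylate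
Product: 14 {(5R,6S,7R)-1-[(tert-butyldimethylsilyl)oxy]-5-[(3R)-3-hydroxy-4-methylpent-4-en-1-yl]-5-methyl-7-[(2-methyl-1,3-dioxolan-2-yl)methyl]-6-[(trimethylsilyl)ethynyl]cyclohept-1-en-2-yl}methanol
Conditions: i-Bu2AlH (3.5 equiv), CH2Cl2, −78 °C; aq. potassium sodium tartrate
Reagents that add atoms: none
Why: 1,2-Reduction of the β-silyloxy enoate by i-Bu2AlH gives the allylic primary alcohol (the future C2 CH2OH) without touching the silyl enol ether, ketal or silylalkyne; no new stereocentre.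

Step 12
Reactants: 14 {(5R,6S,7R)-1-[(tert-butyldimethylsilyl)oxy]-5-[(3R)-3-hydroxy-4-methylpent-4-en-1-yl]-5-methyl-7-[(2-methyl-1,3-dioxolan-2-yl)methyl]-6-[(trimethylsilyl)ethynyl]cyclohept-1-en-2-yl}methanol
Product: 15 (5R,6S,7R)-1-[(tert-butyldimethylsilyl)oxy]-5-methyl-7-[(2-methyl-1,3-dioxolan-2-yl)methyl]-5-{(3R)-4-methyl-3-[(triethylsilyl)oxy]pent-4-en-1-yl}-2-{[(triethylsilyl)oxy]methyl}-6-[(trimethylsilyl)ethynyl]cyclohept-1-ene
Conditions: TESCl, imidazole, CH2Cl2, 0 °C → rt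
Reagents that add atoms: chlorotriethylsilane (CC[Si](Cl)(CC)CC)
Why: Standard silylation of both hydroxyl groups, needed so that the hydrozirconation meets no acidic protons; no stereocentre.

Step 13
Reactants: 15 (5R,6S,7R)-1-[(tert-butyldimethylsilyl)oxy]-5-methyl-7-[(2-methyl-1,3-dioxolan-2-yl)methyl]-5-{(3R)-4-methyl-3-[(triethylsilyl)oxy]pent-4-en-1-yl}-2-{[(triethylsilyl)oxy]methyl}-6-[(trimethylsilyl)ethynyl]cyclohept-1-ene
Product: 16 (5R,6S,7R)-1-[(tert-butyldimethylsilyl)oxy]-6-ethynyl-5-methyl-7-[(2-methyl-1,3-dioxolan-2-yl)methyl]-5-{(3R)-4-methyl-3-[(triethylsilyl)oxy]pent-4-en-1-yl}-2-{[(triethylsilyl)oxy]methyl}cyclohept-1-ene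
Conditions: K2CO3 (0.3 equiv), MeOH, rt
Reagents that add atoms: none
Why: Base-catalysed methanolysis of the C(sp)–Si bond is selective over the O-silyl ethers and the hindered silyl enol ether; no stereocentre.

Step 14
Reactants: 17 3-methylbut-2-enoyl chloride (2 equiv)
Product: 18 bis(3-methylbut-2-enoyl) peroxide
Conditions: 17 (2.0 equiv), H2O2 (30 % aq, 1.0 equiv), pyridine (2.1 equiv), Et2O, 0 °C
Reagents that add atoms: hydrogen peroxide (OO); 3-methylbut-2-enoyl chloride, second equivalent of 17 (CC(C)=CC(Cl)=O)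
Why: Two molecules of the acid chloride acylate the two oxygens of one molecule of hydrogen peroxide, the standard diacyl peroxide synthesis; the product is kept cold in solution and used directly.

Step 15
Reactants: 16 (5R,6S,7R)-1-[(tert-butyldimethylsilyl)oxy]-6-ethynyl-5-methyl-7-[(2-methyl-1,3-dioxolan-2-yl)methyl]-5-{(3R)-4-methyl-3-[(triethylsilyl)oxy]pent-4-en-1-yl}-2-{[(triethylsilyl)oxy]methyl}cyclohept-1-ene; 18 bis(3-methylbut-2-enoyl) peroxide
Product: 20 (E)-2-[(5R,6S,7R)-1-[(tert-butyldimethylsilyl)oxy]-5-methyl-7-[(2-methyl-1,3-dioxolan-2-yl)methyl]-5-{(3R)-4-methyl-3-[(triethylsilyl)oxy]pent-4-en-1-yl}-2-{[(triethylsilyl)oxy]methyl}cyclohept-1-en-6-yl]ethenyl 3-methylbut-2-enoate, via (E)-alkenylzirconocene chloride 19 (not isolated)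
Conditions: Cp2Zr(H)Cl (1.2 equiv), THF, rt; then CuCl (10 mol %), 18 (1.5 equiv), 0 °C → rt
Reagents that add atoms: none
Why: Proposed new method: syn hydrozirconation puts zirconium on the terminal carbon and gives the (E)-alkenylzirconocene, alkenyl transfer to copper followed by oxidative addition of the peroxide O–O bond gives a trivalent copper alkenyl carboxylate, and C–O reductive elimination should release the (E)-enol ester with retention of geometry while the copper carboxylate re-enters by transmetalation; the closest known reaction types are the copper-catalysed electrophilic amination of alkenylzirconocenes with O-benzoylhydroxylamines and the Chan–Lam acyloxylation of alkenylboron reagents.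

Step 16
Reactants: 20 (E)-2-[(5R,6S,7R)-1-[(tert-butyldimethylsilyl)oxy]-5-methyl-7-[(2-methyl-1,3-dioxolan-2-yl)methyl]-5-{(3R)-4-methyl-3-[(triethylsilyl)oxy]pent-4-en-1-yl}-2-{[(triethylsilyl)oxy]methyl}cyclohept-1-en-6-yl]ethenyl 3-methylbut-2-enoate
Product: 23 (E)-2-[(5S,6S,7R)-5-methyl-7-[(2-methyl-1,3-dioxolan-2-yl)methyl]-5-{(3R)-4-methyl-3-[(triethylsilyl)oxy]pent-4-en-1-yl}-1-oxo-2-{[(triethylsilyl)oxy]methyl}cyclohept-2-en-6-yl]ethenyl 3-methylbut-2-enoate, via alpha-phenylselanyl ketone 21 (not isolated), via selenoxide 22 (not isolated)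
Conditions: PhSeCl (1.05 equiv), CH2Cl2, −78 °C; then pyridine, H2O2 (30 % aq), 0 °C → rt
Reagents that add atoms: none
Why: α-Selenenylation of the silyl enol ether at C2 followed by selenoxide syn-elimination, which runs away from the oxygen-bearing CH2OSi carbon and so gives only the endocyclic C2=C3 enone; C7 next to the new ketone is not touched under these near-neutral conditions.

Step 17
Reactants: 23 (E)-2-[(5S,6S,7R)-5-methyl-7-[(2-methyl-1,3-dioxolan-2-yl)methyl]-5-{(3R)-4-methyl-3-[(triethylsilyl)oxy]pent-4-en-1-yl}-1-oxo-2-{[(triethylsilyl)oxy]methyl}cyclohept-2-en-6-yl]ethenyl 3-methylbut-2-enoate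
Product: 24 (E)-2-[(5S,6S,7R)-2-(hydroxymethyl)-5-[(3R)-3-hydroxy-4-methylpent-4-en-1-yl]-5-methyl-1-oxo-7-(2-oxopropyl)cyclohept-2-en-6-yl]ethenyl 3-methylbut-2-enoate (CNP0257974.2)
Conditions: HCl (0.5 M aq), THF, 0 °C → rt
Reagents that add atoms: water (O)
Why: Dilute aqueous acid cleaves the two triethylsilyl ethers and the dioxolane far faster than it hydrolyses the conjugated enol ester or enolises C7, so all four stereocentres and the (E) alkene are kept.

**Compound list**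
1 | methyl levulinate (methyl 4-oxopentanoate) | COC(=O)CCC(C)=O | starting material
2 | methyl 3-(2-methyl-1,3-dioxolan-2-yl)propanoate | COC(=O)CCC1(C)OCCO1 | intermediate
3 | methyl 5-(2-methyl-1,3-dioxolan-2-yl)-3-oxopentanoate | COC(=O)CC(=O)CCC1(C)OCCO1 | intermediate
4 | methyl 2-diazo-5-(2-methyl-1,3-dioxolan-2-yl)-3-oxopentanoate | COC(=O)C(=[N+]=[N-])C(=O)CCC1(C)OCCO1 | intermediate
5 | methyl (Z)-3-[(tert-butyldimethylsilyl)oxy]-2-diazo-5-(2-methyl-1,3-dioxolan-2-yl)pent-3-enoate | COC(=O)C(=[N+]=[N-])/C(O[Si](C)(C)C(C)(C)C)=C/CC1(C)OCCO1 | intermediate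
6 | 3-(trimethylsilyl)prop-2-ynal | C[Si](C)(C)C#CC=O | starting material
7 | (E)-2-methyl-5-(trimethylsilyl)pent-2-en-4-ynal | C[Si](C)(C)C#C/C=C(\C)C=O | intermediate
8 | (E)-trimethyl(4-methylhexa-3,5-dien-1-yn-1-yl)silane | C[Si](C)(C)C#C/C=C(\C)C=C | intermediate
9 | methyl (1S,2R)-1-{(Z)-1-[(tert-butyldimethylsilyl)oxy]-3-(2-methyl-1,3-dioxolan-2-yl)prop-1-en-1-yl}-2-[(E)-5-(trimethylsilyl)pent-2-en-4-yn-2-yl]cyclopropane-1-carboxylate (the two alkenyl groups cis) | COC(=O)[C@@]1(/C(O[Si](C)(C)C(C)(C)C)=C/CC2(C)OCCO2)C[C@@H]1/C(C)=C/C#C[Si](C)(C)C | intermediate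
10 | methyl (6S,7R)-1-[(tert-butyldimethylsilyl)oxy]-5-methyl-7-[(2-methyl-1,3-dioxolan-2-yl)methyl]-6-[(trimethylsilyl)ethynyl]cyclohepta-1,4-diene-2-carboxylate | CC1=CCC(C(=O)OC)=C(O[Si](C)(C)C(C)(C)C)[C@H](CC2(C)OCCO2)[C@@H]1C#C[Si](C)(C)C | intermediate
11 | methyl (5R,6S,7R)-1-[(tert-butyldimethylsilyl)oxy]-5-{3-[methoxy(methyl)amino]-3-oxopropyl}-5-methyl-7-[(2-methyl-1,3-dioxolan-2-yl)methyl]-6-[(trimethylsilyl)ethynyl]cyclohept-1-ene-2-carboxylate | CON(C)C(=O)CC[C@@]1(C)CCC(C(=O)OC)=C(O[Si](C)(C)C(C)(C)C)[C@H](CC2(C)OCCO2)[C@@H]1C#C[Si](C)(C)C | intermediate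
12 | methyl (5R,6S,7R)-1-[(tert-butyldimethylsilyl)oxy]-5-methyl-5-(4-methyl-3-oxopent-4-en-1-yl)-7-[(2-methyl-1,3-dioxolan-2-yl)methyl]-6-[(trimethylsilyl)ethynyl]cyclohept-1-ene-2-carboxylate | C=C(C)C(=O)CC[C@@]1(C)CCC(C(=O)OC)=C(O[Si](C)(C)C(C)(C)C)[C@H](CC2(C)OCCO2)[C@@H]1C#C[Si](C)(C)C | intermediate
13 | methyl (5R,6S,7R)-1-[(tert-butyldimethylsilyl)oxy]-5-[(3R)-3-hydroxy-4-methylpent-4-en-1-yl]-5-methyl-7-[(2-methyl-1,3-dioxolan-2-yl)methyl]-6-[(trimethylsilyl)ethynyl]cyclohept-1-ene-2-carboxylate | C=C(C)[C@H](O)CC[C@@]1(C)CCC(C(=O)OC)=C(O[Si](C)(C)C(C)(C)C)[C@H](CC2(C)OCCO2)[C@@H]1C#C[Si](C)(C)C | intermediate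
14 | {(5R,6S,7R)-1-[(tert-butyldimethylsilyl)oxy]-5-[(3R)-3-hydroxy-4-methylpent-4-en-1-yl]-5-methyl-7-[(2-methyl-1,3-dioxolan-2-yl)methyl]-6-[(trimethylsilyl)ethynyl]cyclohept-1-en-2-yl}methanol | C=C(C)[C@H](O)CC[C@@]1(C)CCC(CO)=C(O[Si](C)(C)C(C)(C)C)[C@H](CC2(C)OCCO2)[C@@H]1C#C[Si](C)(C)C | intermediate
15 | (5R,6S,7R)-1-[(tert-butyldimethylsilyl)oxy]-5-methyl-7-[(2-methyl-1,3-dioxolan-2-yl)methyl]-5-{(3R)-4-methyl-3-[(triethylsilyl)oxy]pent-4-en-1-yl}-2-{[(triethylsilyl)oxy]methyl}-6-[(trimethylsilyl)ethynyl]cyclohept-1-ene | C=C(C)[C@H](O[Si](CC)(CC)CC)CC[C@@]1(C)CCC(CO[Si](CC)(CC)CC)=C(O[Si](C)(C)C(C)(C)C)[C@H](CC2(C)OCCO2)[C@@H]1C#C[Si](C)(C)C | intermediate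
16 | (5R,6S,7R)-1-[(tert-butyldimethylsilyl)oxy]-6-ethynyl-5-methyl-7-[(2-methyl-1,3-dioxolan-2-yl)methyl]-5-{(3R)-4-methyl-3-[(triethylsilyl)oxy]pent-4-en-1-yl}-2-{[(triethylsilyl)oxy]methyl}cyclohept-1-ene | C=C(C)[C@H](O[Si](CC)(CC)CC)CC[C@@]1(C)CCC(CO[Si](CC)(CC)CC)=C(O[Si](C)(C)C(C)(C)C)[C@H](CC2(C)OCCO2)[C@@H]1C#C | intermediate
17 | 3-methylbut-2-enoyl chloride | CC(C)=CC(Cl)=O | starting material
18 | bis(3-methylbut-2-enoyl) peroxide | CC(C)=CC(=O)OOC(=O)C=C(C)C | intermediate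
19 | chlorobis(cyclopentadienyl){(E)-2-[ring C6 of 16]ethenyl}zirconium, ring and side-chain stereocentres as in 16 (Cp drawn η1) | C=C(C)[C@H](O[Si](CC)(CC)CC)CC[C@@]1(C)CCC(CO[Si](CC)(CC)CC)=C(O[Si](C)(C)C(C)(C)C)[C@H](CC2(C)OCCO2)[C@@H]1/C=C/[Zr](Cl)(C2C=CC=C2)C2C=CC=C2 | intermediate
20 | (E)-2-[(5R,6S,7R)-1-[(tert-butyldimethylsilyl)oxy]-5-methyl-7-[(2-methyl-1,3-dioxolan-2-yl)methyl]-5-{(3R)-4-methyl-3-[(triethylsilyl)oxy]pent-4-en-1-yl}-2-{[(triethylsilyl)oxy]methyl}cyclohept-1-en-6-yl]ethenyl 3-methylbut-2-enoate | C=C(C)[C@H](O[Si](CC)(CC)CC)CC[C@@]1(C)CCC(CO[Si](CC)(CC)CC)=C(O[Si](C)(C)C(C)(C)C)[C@H](CC2(C)OCCO2)[C@@H]1/C=C/OC(=O)C=C(C)C | intermediate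
21 | (E)-2-[(5S,6S,7R)-5-methyl-7-[(2-methyl-1,3-dioxolan-2-yl)methyl]-5-{(3R)-4-methyl-3-[(triethylsilyl)oxy]pent-4-en-1-yl}-1-oxo-2-(phenylselanyl)-2-{[(triethylsilyl)oxy]methyl}cycloheptan-6-yl]ethenyl 3-methylbut-2-enoate (C2 epimers) | C=C(C)[C@H](O[Si](CC)(CC)CC)CC[C@@]1(C)CCC(CO[Si](CC)(CC)CC)([Se]c2ccccc2)C(=O)[C@H](CC2(C)OCCO2)[C@@H]1/C=C/OC(=O)C=C(C)C | intermediate
22 | selenoxide of 21: the same compound with a 2-(phenylseleninyl) group (C2 and Se epimers) | C=C(C)[C@H](O[Si](CC)(CC)CC)CC[C@@]1(C)CCC(CO[Si](CC)(CC)CC)([Se](=O)c2ccccc2)C(=O)[C@H](CC2(C)OCCO2)[C@@H]1/C=C/OC(=O)C=C(C)C | intermediate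
23 | (E)-2-[(5S,6S,7R)-5-methyl-7-[(2-methyl-1,3-dioxolan-2-yl)methyl]-5-{(3R)-4-methyl-3-[(triethylsilyl)oxy]pent-4-en-1-yl}-1-oxo-2-{[(triethylsilyl)oxy]methyl}cyclohept-2-en-6-yl]ethenyl 3-methylbut-2-enoate | C=C(C)[C@H](O[Si](CC)(CC)CC)CC[C@@]1(C)CC=C(CO[Si](CC)(CC)CC)C(=O)[C@H](CC2(C)OCCO2)[C@@H]1/C=C/OC(=O)C=C(C)C | intermediate
24 | (E)-2-[(5S,6S,7R)-2-(hydroxymethyl)-5-[(3R)-3-hydroxy-4-methylpent-4-en-1-yl]-5-methyl-1-oxo-7-(2-oxopropyl)cyclohept-2-en-6-yl]ethenyl 3-methylbut-2-enoate | C=C(C)[C@H](O)CC[C@@]1(C)CC=C(CO)C(=O)[C@H](CC(C)=O)[C@@H]1/C=C/OC(=O)C=C(C)C | target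

**Totals**
Total step count: 17. Longest linear sequence: 14 steps (steps 1–4, 7–13, 15–17).

**Steps most likely to fail**

Step 15 (the proposed new method). The peroxide may be consumed by residual hydride or by radical paths, and alkenyl homocoupling may compete with C–O bond formation. The fallback uses known chemistry, sets out from 16 and comes back at 20. Hydroboration of the alkyne with catecholborane (dicyclohexylborane cat., THF, rt) gives the (E)-alkenyl catecholboronate F3. Water hydrolyses it to the (E)-alkenylboronic acid F4. Chan–Lam–Evans coupling of F4 with 3-methylbut-2-enoic acid (Cu(OAc)2, Et3N, 4 Å molecular sieves, air, CH2Cl2, rt) then gives 20 with retention of the (E) geometry.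

Step 8. The quaternary centre is formed next to a substituted carbon, the alkynyl group at C6 is small, and the face selectivity or the efficiency of the iron hydride coupling may be low. The fallback generates the same C5 radical at room temperature by another route; it sets out from 10 and comes back at 11. Mukaiyama hydration of the C4=C5 alkene (Co(acac)2, PhSiH3, O2, i-PrOH) gives the tertiary C5 alcohol F1. Acylation with chloro N-phthalimidoyl oxalate (Et3N, DMAP, CH2Cl2) gives the tert-alkyl N-phthalimidoyl oxalate F2. Visible-light photoredox fragmentation ([Ru(bpy)3](PF6)2, Hantzsch ester, i-Pr2NEt·HBF4, blue LEDs) in the presence of N-methoxy-N-methylacrylamide then gives 11, the acceptor again entering trans to the C6 and C7 groups.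

Step 16. PhSeCl could also add to the isopropenyl or enol ester alkene, and the oxidant could damage the enol ester. The fallback replaces the selenium sequence by a Saegusa–Ito dehydrosilylation; it sets out from 20 and comes back at 23. Pd(OAc)2 (1.2 equiv) in MeCN at rt reacts only at the silyl enol ether and gives 23 directly by β-hydride elimination into the ring. No new compound arises on this way (F0).

**Further compounds**
F1 | step 8 | methyl 1-[(tert-butyldimethylsilyl)oxy]-5-hydroxy-5-methyl-7-[(2-methyl-1,3-dioxolan-2-yl)methyl]-6-[(trimethylsilyl)ethynyl]cyclohept-1-ene-2-carboxylate (C5 epimers; C6 and C7 as in 10) | CC1(O)CCC(C(=O)OC)=C(O[Si](C)(C)C(C)(C)C)[C@H](CC2(C)OCCO2)[C@@H]1C#C[Si](C)(C)C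
F2 | step 8 | N-phthalimidoyl oxalate of F1 (C5 epimers; C6 and C7 as in 10) | CC1(OC(=O)C(=O)ON2C(=O)c3ccccc3C2=O)CCC(C(=O)OC)=C(O[Si](C)(C)C(C)(C)C)[C@H](CC2(C)OCCO2)[C@@H]1C#C[Si](C)(C)C
F3 | step 15 | (E)-alkenyl catecholboronate from 16 (2-alkenyl-1,3,2-benzodioxaborole; stereocentres as in 16) | C=C(C)[C@H](O[Si](CC)(CC)CC)CC[C@@]1(C)CCC(CO[Si](CC)(CC)CC)=C(O[Si](C)(C)C(C)(C)C)[C@H](CC2(C)OCCO2)[C@@H]1/C=C/B2Oc3ccccc3O2
F4 | step 15 | (E)-alkenylboronic acid from 16 (stereocentres as in 16) | C=C(C)[C@H](O[Si](CC)(CC)CC)CC[C@@]1(C)CCC(CO[Si](CC)(CC)CC)=C(O[Si](C)(C)C(C)(C)C)[C@H](CC2(C)OCCO2)[C@@H]1/C=C/B(O)O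
F0 | step 16 | none | none
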